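Remark on the chemistry (assumption): ring B of the target is written as one dienol tautomer of a 2-acylcyclohexane-1,3,5-trione. The tautomers interconvert, so the route aims at the constitution only. The target has no stereocentre and no alkene geometry to set.

## Structural features

Sarothralin contains three carbocycles: benzene ring A, the phenyl ring of a benzoyl group on position A6, and ring B, a 6,6-dimethyl-2-(2-methylpropanoyl)cyclohexane-1,3,5-trione drawn as a dienol. Ring B is tied to position A4 through one methylene carbon. Around ring A the substituents run: position A1 O-prenyl, A2 H, A3 OH, A4 CH2, A5 OH, A6 C(=O)Ph, so a phloroglucinol oxygen pattern carries one ether and two free hydroxyls. With no stereocentre, every problem is one of regiochemistry. The fragile parts are the aryl prenyl ether (acid, Lewis acids, pi-allyl-forming metals, heat), the methylene bridge between two enolic rings (retro-Michael exchange in base) and the acidic enols of ring B (over-alkylation). The real difficulty is threefold: telling three phloroglucinol oxygens apart so that only the A1 oxygen is alkylated, placing the benzoyl group between A1 and A5, and forming the bridge at A4 and not at A2 without symmetrical dimers. The key step uses the fact that the ketone carbon on A6 and the ether oxygen on A1 sit on neighbouring ring carbons, with the A5 oxygen on the other side of A6. Both bonds can therefore come from the acyl–oxygen bond of a carboxylic acid adding across an aryne whose triple bond joins A1 and A6, with the A5 oxygen steering the direction of addition.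

## Logic of the disconnections

**23 to 16 and 20.** The bonds A4–CH2 and CH2–C(ring B) are cut. Both halves derive from 1, and 20 has a single nucleophilic ring carbon. The gain is a convergent split of 31 carbons into 18 + 12 + 1. The demand is that the one-carbon unit is placed on 20 first (21, then 22), so that 16 never meets a free one-carbon electrophile, and that ring A reacts at A4 and not at A2.

**20 to 18, then to 1 and 17.** The two C–CH3 bonds at the quaternary ring carbon are cut, then the ring–acyl bond. This reduces ring B to 1 and a four-carbon acyl chloride. The forward steps must stop at monoacylation and at two methyl groups on the same carbon.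

**16 to 14, then to 12 and 13.** The two O–CH2OCH3 bonds are cut first, then the A1 oxygen–allyl carbon bond. In 12 only the A1 hydroxyl is free, so the prenylation needs no choice among three oxygens. The price is that the later acetal cleavage must spare the allylic ether.

**12 to 8 and 9 (key).** The bonds A6–C(=O) and A1–O are cut together. Both are formed when aryne 10 inserts into the acyl–oxygen bond of 9. One step then delivers the benzophenone carbon skeleton and the differentiation of the A1 oxygen. The demands are correct orientation of addition to 10 and acyl transfer in 11 faster than its protonation. The connectivity of 8 and 12 was checked against ring A: the C–OTf carbon of 8 becomes A1, the C–Si carbon becomes A6, and the MOM-oxy carbons are A5 and A3. Nothing in these structures needs correcting. The design is tightened only in how 8 is made (amine-directed ortho bromination) and in how the bridge carbon is introduced (on 20 first).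

**8 to 5, 4, 3 and 1.** The C–Si and O–S bonds are cut (silyl migration from oxygen to carbon, then triflation), then O–Si, then C–Br, then two O–CH2OCH3 bonds. This leads back to symmetrical 1. The demands are bromination next to the free hydroxyl and not para to it, and acceptance of a statistical double protection in the first step on a cheap material.

## Other disconnections considered

**Alternative 1:** The cut lies inside ring B (B1–B2 and B4–B5), so ring B is grown on a ring A that already carries the benzoyl, prenyl and MOM groups. In the forward key step the dianion of the aryl-substituted diketone, compound A2, would be acylated at its terminal methylene by the diester, compound A3. The central diketone carbon would then close ring B on the second ester (six-membered Claisen-type acylation) to give compound A1, the bis-MOM ether of 23.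
- In its favour: the quaternary carbon arrives ready-made in compound A3, so the methylation control problem of step 9 disappears. The methylene link is already in place, so neither A2/A4 competition at the union nor symmetrical dimers can arise. On these two points the alternative is better than the chosen plan.
- Against it: compound A2 needs a four-carbon-linked chain attached to position A4 of a crowded ring A, so the A4-versus-A2 question is moved earlier and not removed. A carbanionic dianion must coexist with a diaryl ketone that is an electrophile. Both ester carbonyls of compound A3 flank a quaternary carbon and should be slow acceptors. Compound A1 is a strong carbon acid that consumes base.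
- Comparison: the last step would still be acidic removal of two MOM groups beside the prenyl ether, so on that point the plans are equal. Mechanistically the chosen plan uses enol alkylation and Mannich/Michael chemistry near room temperature where the alternative uses cryogenic polyanion chemistry. In step economy the alternative should be longer, because reaching compound A2 costs at least the steps needed for 16 plus the chain construction.

**Alternative 2:** The three aryl C–O bonds at positions A1, A3 and A5 are cut, leaving the trifluoro ketone, compound A5. In the forward key step the lithium alkoxide, compound A6, would displace one ortho fluoride under chelation of lithium to the ketone oxygen. The potassium alkoxide, compound A7, would then displace the para and the second ortho fluoride in the same flask to give compound A4. Deallylation with zerovalent palladium would lead to 16, and step 10 would finish the synthesis.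
- In its favour: it is by far the shortest way to 16 (about three steps where the chosen plan needs seven), which makes it better in step economy. Its deprotection is non-acidic, in principle kinder to the prenyl ether than step 7.
- Against it: the para fluoride is intrinsically the most activated position, so the first substitution rests on a chelation effect that depends on solvent and aggregation. The third substitution occurs on a ring that already carries two alkoxy donors and would need forcing conditions. Under those conditions alkoxides can exchange with ethers already installed, add to the ketone, or trigger allyl rearrangements. Zerovalent palladium can also ionise an aryl prenyl ether whose phenoxide is stabilised by an ortho ketone.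
- Comparison: in the chosen plan the A1 oxygen is distinguished structurally (one free hydroxyl in 12), whereas here it is distinguished kinetically. Both plans share step 10 and its risks, so there they are equal.

**Alternative 3:** The bonds A6–C(=O) and C(=O)–phenyl are cut. In the forward key step the aryl iodide, compound A9, the boronic acid, compound A10, and carbon monoxide, compound A11, would be joined by a carbonylative Suzuki coupling (divalent palladium phosphine precatalyst, carbonate base) to give the keto aldehyde, compound A8. Compound A9 would come from the mirror-symmetric aldehyde, compound A12, by iodination at either of its two equivalent ring positions.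
- In its favour: the future bridge carbon sits on position A4 from the outset as a formyl group placed by symmetry, so the A2/A4 question of step 10 does not arise. On this point the alternative is better than the chosen plan. The benzoyl group is assembled from simple components.
- Against it: the C–I bond of compound A9 lies between two ortho oxygen substituents on an electron-rich ring, so oxidative addition and CO insertion should be slow and direct biaryl coupling competes. Zerovalent palladium formed in the cycle may ionise the prenyl ether. Afterwards compound A8 must be condensed with 20 and the arylidene reduced to the CH2 link in the presence of a diaryl ketone and an alkene.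
- Comparison: MOM removal beside the prenyl ether remains, so there the plans are equal, and the step counts are similar. The chosen key step is metal-free, has a close precedent class and leaves a single free hydroxyl, whereas this key step depends on a hindered three-component coupling.

Key step: step 5

## Route

**Step 1**
Reactants: 1 phloroglucinol
Product: 3 3,5-bis(methoxymethoxy)phenol, via 5-(methoxymethoxy)benzene-1,3-diol 2 (not isolated)
Conditions: MOMCl (2.0 equiv), i-Pr2NEt (2.2 equiv), DMF/CH2Cl2, 0 °C to rt
Reagents that add atoms: chloromethyl methyl ether, COCCl
Why: Base-mediated O-alkylation of a phenol by a chloromethyl ether (Williamson-type acetal formation); the three hydroxyls of 1 are equivalent, so two equivalents of MOMCl should give 3 as the main component of a statistical mixture, from which the mono-ether 2 and the tris-ether are separated by chromatography and recycled.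

**Step 2**
Reactants: 3 3,5-bis(methoxymethoxy)phenol
Product: 4 2-bromo-3,5-bis(methoxymethoxy)phenol
Conditions: NBS (1.0 equiv), i-Pr2NH (0.1 equiv), CH2Cl2, −78 to 0 °C
Reagents that add atoms: N-bromosuccinimide, O=C1CCC(=O)N1Br
Why: Electrophilic aromatic bromination; the secondary amine forms an N-bromoamine that is hydrogen-bonded to the free hydroxyl and delivers bromine to the neighbouring carbon, while the para carbon is flanked by two MOM-oxy groups, so the ortho isomer (both ortho positions are equivalent) should predominate, and low temperature with one equivalent of NBS limits dibromination.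

**Step 3**
Reactants: 4 2-bromo-3,5-bis(methoxymethoxy)phenol
Product: 5 [2-bromo-3,5-bis(methoxymethoxy)phenoxy]trimethylsilane
Conditions: (Me3Si)2NH, THF, 65 °C; volatiles removed in vacuo
Reagents that add atoms: hexamethyldisilazane, C[Si](C)(C)N[Si](C)(C)C
Why: O-silylation of a phenol with hexamethyldisilazane, which needs no added base and leaves only ammonia; the moisture-sensitive ether 5 is used crude.

**Step 4**
Reactants: 5 [2-bromo-3,5-bis(methoxymethoxy)phenoxy]trimethylsilane
Product: 8 3,5-bis(methoxymethoxy)-2-(trimethylsilyl)phenyl trifluoromethanesulfonate, via aryllithium 6 (not isolated), via lithium silylphenoxide 7 (not isolated)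
Conditions: n-BuLi (1.1 equiv), THF, −100 to −78 °C; then Tf2O (1.2 equiv), −100 to −78 °C
Reagents that add atoms: trifluoromethanesulfonic anhydride, O=S(=O)(OS(=O)(=O)C(F)(F)F)C(F)(F)F
Why: Bromine–lithium exchange gives 6, the trimethylsilyl group then shifts from oxygen to the adjacent carbanion (retro-Brook 1,3 O→C migration, driven by formation of phenoxide 7), and Tf2O sulfonylates the phenoxide oxygen; the MOM ethers are inert to n-BuLi at this temperature.

**Step 5**
Reactants: 8 3,5-bis(methoxymethoxy)-2-(trimethylsilyl)phenyl trifluoromethanesulfonate, 9 benzoic acid
Product: 12 2-hydroxy-4,6-bis(methoxymethoxy)benzophenone, via 3,5-bis(methoxymethoxy)benzyne 10 (not isolated), via cesium aryl anion 11 (not isolated)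
Conditions: CsF (4 equiv), 9 (1.2 equiv), THF, 125 °C, sealed tube
Reagents that add atoms: none
Why: Fluoride attacks the silicon of 8 and triflate leaves from the neighbouring carbon, which sets free aryne 10, whose triple bond joins the carbons that become A1 and A6. Benzoate, formed from 9 and CsF, adds through oxygen to A1, the aryne carbon remote from the MOM-oxy group on A5, because that oxygen distorts the aryne and stabilises by induction the negative charge developing on A6, so the adduct is aryl anion 11. Anion 11 then attacks its own ester carbonyl in a 1,3 O→C acyl shift through a four-membered cyclic transition structure, and cleavage of the ester C–O bond gives the phenoxide of 12, which is protonated in the flask or on work-up. The closest known reaction type is the insertion of arynes into the C–O bond of carboxylic acids to give ortho-hydroxyaryl ketones under CsF in hot THF, a member of the family of aryne sigma-bond insertions. No ring is closed and no stereocentre is formed; the two new bonds are A1–O and A6–C(=O). Three selectivities are needed: the orientation of addition, secured by the A5 oxygen as described; acyl transfer faster than protonation of 11, secured by the high temperature, dry CsF and only a small excess of 9; and no further arylation of the product, secured because its phenoxide is chelated and hindered and because 9, not 8, is in excess. The MOM acetals should tolerate fluoride and the weakly acidic bifluoride. The result is a benzophenone with exactly one free hydroxyl, on the oxygen that must carry the prenyl group.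

**Step 6**
Reactants: 12 2-hydroxy-4,6-bis(methoxymethoxy)benzophenone, 13 1-bromo-3-methylbut-2-ene
Product: 14 2,4-bis(methoxymethoxy)-6-[(3-methylbut-2-en-1-yl)oxy]benzophenone
Conditions: K2CO3 (2 equiv), DMF, rt to 40 °C
Reagents that add atoms: none
Why: Williamson ether synthesis (SN2 at the primary allylic bromide) on the only free hydroxyl of 12; carbonate in a dipolar aprotic solvent favours O- over C-alkylation, and the mild temperature keeps the new allyl aryl ether away from Claisen rearrangement.

**Step 7**
Reactants: 14 2,4-bis(methoxymethoxy)-6-[(3-methylbut-2-en-1-yl)oxy]benzophenone
Product: 16 2,4-dihydroxy-6-[(3-methylbut-2-en-1-yl)oxy]benzophenone, via mono-MOM ether 15 (not isolated)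
Conditions: HCl (ca. 0.5 M) in MeOH, 0 °C to rt, stopped as soon as 15 is consumed
Reagents that add atoms: none
Why: Acid-catalysed transacetalisation of the two aryl MOM ethers with methanol; both sit on phenols conjugated to the benzoyl group, so the acetal C–O bonds ionise (methoxymethyl cation) far more readily than the allylic C–O bond of the prenyl ether, and dilute acid at or below room temperature should remove the ortho MOM group first (15) and then the para one while the prenyl ether stays.

**Step 8**
Reactants: 1 phloroglucinol, 17 isobutyryl chloride
Product: 18 2-methyl-1-(2,4,6-trihydroxyphenyl)propan-1-one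
Conditions: AlCl3 (3.5 equiv), PhNO2, rt to 60 °C; aq. HCl work-up
Reagents that add atoms: none
Why: Friedel–Crafts C-acylation of the symmetrical, strongly activated ring of 1 (all ring CH positions are equivalent); the first acyl group and its aluminium chelate deactivate the ring against a second acylation.

**Step 9**
Reactants: 18 2-methyl-1-(2,4,6-trihydroxyphenyl)propan-1-one
Product: 20 isobutyrylfilicinic acid [3,5-dihydroxy-6,6-dimethyl-2-(2-methylpropanoyl)cyclohexa-2,4-dien-1-one], via C-methyl ketone 19 (not isolated)
Conditions: NaOMe (3.5 equiv), MeI (2.2 equiv), MeOH, 0 °C to rt; aq. HCl work-up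
Reagents that add atoms: iodomethane, CI
Why: Base-mediated C-methylation of the acylphloroglucinol polyanion; after the first methyl (19) the methyl-bearing carbon is the most electron-rich enolate carbon, so the second MeI should add there and dearomatise the ring to the geminal dimethyl triketone 20, and limiting MeI to about two equivalents restrains methylation at the last ring CH.

**Step 10**
Reactants: 20 isobutyrylfilicinic acid, 16 2,4-dihydroxy-6-[(3-methylbut-2-en-1-yl)oxy]benzophenone
Product: 23 sarothralin, via Mannich base hydroiodide 21 (not isolated), via methylene triketone 22 (not isolated)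
Conditions: Me2N+=CH2 I− (1.0 equiv), MeCN, rt; then 16 (1.1 equiv), 60 °C
Reagents that add atoms: N,N-dimethylmethyleneiminium iodide, C=[N+](C)C.[I-]
Why: Mannich reaction of the single nucleophilic ring carbon of 20 with the preformed iminium salt gives 21, which on warming loses dimethylamine (retro-Michael, E1cB-like) to the methylene triketone 22; 22 alkylates ring A of 16 in a Friedel–Crafts-type Michael addition, expected at position A4, which lies between two free hydroxyls and is less hindered than A2 beside the prenyloxy group, and because 16 never meets free formaldehyde, methylene-bridged dimers of ring A cannot form.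

## Compound list

1 | phloroglucinol (benzene-1,3,5-triol) | Oc1cc(O)cc(O)c1 | starting material
2 | 5-(methoxymethoxy)benzene-1,3-diol | COCOc1cc(O)cc(O)c1 | intermediate (not isolated)
3 | 3,5-bis(methoxymethoxy)phenol | COCOc1cc(O)cc(OCOC)c1 | intermediate
4 | 2-bromo-3,5-bis(methoxymethoxy)phenol | COCOc1cc(O)c(Br)c(OCOC)c1 | intermediate
5 | [2-bromo-3,5-bis(methoxymethoxy)phenoxy]trimethylsilane | COCOc1cc(O[Si](C)(C)C)c(Br)c(OCOC)c1 | intermediate
6 | [2-lithio-3,5-bis(methoxymethoxy)phenoxy]trimethylsilane | COCOc1cc(O[Si](C)(C)C)c([Li])c(OCOC)c1 | intermediate (not isolated)
7 | lithium 3,5-bis(methoxymethoxy)-2-(trimethylsilyl)phenoxide | COCOc1cc([O-])c([Si](C)(C)C)c(OCOC)c1.[Li+] | intermediate (not isolated)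
8 | 3,5-bis(methoxymethoxy)-2-(trimethylsilyl)phenyl trifluoromethanesulfonate | COCOc1cc(OCOC)c([Si](C)(C)C)c(OS(=O)(=O)C(F)(F)F)c1 | intermediate
9 | benzoic acid | OC(=O)c1ccccc1 | starting material
10 | 3,5-bis(methoxymethoxy)benzyne (1,2-didehydro-3,5-bis(methoxymethoxy)benzene) | COCOC1=CC#CC(OCOC)=C1 | intermediate (not isolated)
11 | cesium 2-(benzoyloxy)-4,6-bis(methoxymethoxy)benzenide (carbanion between the benzoyloxy and a MOM-oxy group) | COCOc1cc(OC(=O)c2ccccc2)[c-]c(OCOC)c1.[Cs+] | intermediate (not isolated)
12 | 2-hydroxy-4,6-bis(methoxymethoxy)benzophenone | COCOc1cc(O)c(C(=O)c2ccccc2)c(OCOC)c1 | intermediate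
13 | 1-bromo-3-methylbut-2-ene | CC(C)=CCBr | starting material
14 | 2,4-bis(methoxymethoxy)-6-[(3-methylbut-2-en-1-yl)oxy]benzophenone | COCOc1cc(OCC=C(C)C)c(C(=O)c2ccccc2)c(OCOC)c1 | intermediate
15 | 2-hydroxy-4-(methoxymethoxy)-6-[(3-methylbut-2-en-1-yl)oxy]benzophenone | COCOc1cc(O)c(C(=O)c2ccccc2)c(OCC=C(C)C)c1 | intermediate (not isolated)
16 | 2,4-dihydroxy-6-[(3-methylbut-2-en-1-yl)oxy]benzophenone | CC(C)=CCOc1cc(O)cc(O)c1C(=O)c1ccccc1 | intermediate
17 | isobutyryl chloride (2-methylpropanoyl chloride) | CC(C)C(Cl)=O | starting material
18 | 2-methyl-1-(2,4,6-trihydroxyphenyl)propan-1-one | CC(C)C(=O)c1c(O)cc(O)cc1O | intermediate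
19 | 2-methyl-1-(2,4,6-trihydroxy-3-methylphenyl)propan-1-one | CC(C)C(=O)c1c(O)cc(O)c(C)c1O | intermediate (not isolated)
20 | isobutyrylfilicinic acid, 3,5-dihydroxy-6,6-dimethyl-2-(2-methylpropanoyl)cyclohexa-2,4-dien-1-one | CC(C)C(=O)C1=C(O)C=C(O)C(C)(C)C1=O | intermediate
21 | 4-[(dimethylamino)methyl]-3,5-dihydroxy-6,6-dimethyl-2-(2-methylpropanoyl)cyclohexa-2,4-dien-1-one hydroiodide | C[NH+](C)CC1=C(O)C(C)(C)C(=O)C(C(=O)C(C)C)=C1O.[I-] | intermediate (not isolated)
22 | 3-hydroxy-6,6-dimethyl-4-methylidene-2-(2-methylpropanoyl)cyclohex-2-ene-1,5-dione | C=C1C(=O)C(C)(C)C(=O)C(C(=O)C(C)C)=C1O | intermediate (not isolated)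
23 | sarothralin, 4-({3-benzoyl-2,6-dihydroxy-4-[(3-methylbut-2-en-1-yl)oxy]phenyl}methyl)-3,5-dihydroxy-6,6-dimethyl-2-(2-methylpropanoyl)cyclohexa-2,4-dien-1-one | CC(C)=CCOc1cc(O)c(CC2=C(O)C(C)(C)C(=O)C(C(=O)C(C)C)=C2O)c(O)c1C(=O)c1ccccc1 | target

## Step count and least certain steps

Total: 10 steps. Longest linear sequence: 8 steps (steps 1 to 7, then step 10, from 1). The ring B branch (steps 8 and 9) joins at step 10.

**Step 5 (key step).** The most likely failure is protonation of anion 11 before the 1,3 acyl shift, which would stop at O-arylation. Less likely is addition of benzoate to the other aryne carbon. The fallback sets out from 4 and 9 and comes back at 12. It generates the same ortho-acyloxyaryl anion without an aryne, so its position is fixed by the bromine. 4 is esterified with 9 (EtN=C=N(CH2)3NMe2·HCl, catalytic 4-(dimethylamino)pyridine, CH2Cl2) to 2-bromo-3,5-bis(methoxymethoxy)phenyl benzoate F1. Bromine–lithium exchange (n-BuLi, THF, −100 °C) then triggers an anionic Fries-type 1,3 O→C benzoyl shift, which should give 12 after protonation.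

**Step 2.** The most likely failure is bromination para to the hydroxyl or twofold bromination, since every free ring position is activated by three oxygens. The fallback sets out from 3 and comes back at 8, replacing bromination by directed metalation. 3 is carbamoylated (i-PrNCO, catalytic Et3N, CH2Cl2) to 3,5-bis(methoxymethoxy)phenyl N-isopropylcarbamate F2. After N-silylation in the flask (Me3SiOTf, TMEDA, Et2O), n-BuLi/TMEDA at −78 °C should lithiate between the carbamate and a MOM-oxy group, the site held by the strongest directing group. Me3SiCl then gives 3,5-bis(methoxymethoxy)-2-(trimethylsilyl)phenyl N-isopropylcarbamate F3. Cleavage of the carbamate (DBU, Et2NH, MeCN, 40 °C) and triflation of the phenoxide in the same flask (PhNTf2) should give 8.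

**Step 7.** The most likely failure is acid-induced loss or solvolysis of the prenyl ether while the slower para MOM group is being removed. The fallback sets out from 12 and comes back at 16, moving the acid treatment to a stage without a prenyl group. Both MOM groups of 12 are removed (HCl, MeOH, 50 °C) to give symmetrical 2,4,6-trihydroxybenzophenone F4. The unchelated and most acidic para hydroxyl is silylated (i-Pr3SiCl, imidazole, DMF, 0 °C) to 2,6-dihydroxy-4-(triisopropylsilyloxy)benzophenone F5. One of the two equivalent chelated hydroxyls is alkylated with 13 (K2CO3, acetone, rt) to 2-hydroxy-6-[(3-methylbut-2-en-1-yl)oxy]-4-(triisopropylsilyloxy)benzophenone F6; the remaining hydroxyl stays chelated and should resist a second alkylation. Fluoride (n-Bu4NF, AcOH, THF, 0 °C) then frees 16.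

**Step 9.** The most likely failure is under- and over-methylation (a third methyl at the last ring CH, or O-methylation), because each methylated intermediate is still an enolate. The fallback sets out from 17 and comes back at 20, building ring B with the quaternary carbon already in place. 17 acylates the lithium enolate of acetone (LiN(i-Pr)2, THF, −78 °C) to 5-methylhexane-2,4-dione F7. Its dianion (LiN(i-Pr)2, THF, −78 to 0 °C) is acylated at the methyl terminus by dimethyl 2,2-dimethylmalonate A3 to methyl 2,2,8-trimethyl-3,5,7-trioxononanoate F8. Claisen-type ring closure of the central diketone carbon on the remaining ester (NaOMe, MeOH, reflux) should give 20.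

**Step 10.** The most likely failures are alkylation of ring A through A2 and not A4, double alkylation of ring A, and exchange of the methylene bridge leading to symmetrical products. The fallback sets out from 16 and comes back at 23. It reverses the roles of the partners, so that the regiochemistry is fixed and purified on a small ring A derivative before the union. 16 is aminomethylated (Me2N+=CH2 I−, CH2Cl2, rt) to 3-[(dimethylamino)methyl]-2,4-dihydroxy-6-[(3-methylbut-2-en-1-yl)oxy]benzophenone F9, which is freed from any A2 isomer by crystallisation or chromatography. Heating F9 with 20 (dioxane, 100 °C) should expel dimethylamine to an ortho-quinone methide that is captured by the ring carbon of 20, giving 23.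

## Further compounds

F1 | step 5 | 2-bromo-3,5-bis(methoxymethoxy)phenyl benzoate | COCOc1cc(OC(=O)c2ccccc2)c(Br)c(OCOC)c1
F2 | step 2 | 3,5-bis(methoxymethoxy)phenyl N-isopropylcarbamate | COCOc1cc(OC(=O)NC(C)C)cc(OCOC)c1
F3 | step 2 | 3,5-bis(methoxymethoxy)-2-(trimethylsilyl)phenyl N-isopropylcarbamate | COCOc1cc(OC(=O)NC(C)C)c([Si](C)(C)C)c(OCOC)c1
F4 | step 7 | 2,4,6-trihydroxybenzophenone | O=C(c1ccccc1)c1c(O)cc(O)cc1O
F5 | step 7 | 2,6-dihydroxy-4-(triisopropylsilyloxy)benzophenone | CC(C)[Si](Oc1cc(O)c(C(=O)c2ccccc2)c(O)c1)(C(C)C)C(C)C
F6 | step 7 | 2-hydroxy-6-[(3-methylbut-2-en-1-yl)oxy]-4-(triisopropylsilyloxy)benzophenone | CC(C)=CCOc1cc(O[Si](C(C)C)(C(C)C)C(C)C)cc(O)c1C(=O)c1ccccc1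
F7 | step 9 | 5-methylhexane-2,4-dione | CC(=O)CC(=O)C(C)C
F8 | step 9 | methyl 2,2,8-trimethyl-3,5,7-trioxononanoate | COC(=O)C(C)(C)C(=O)CC(=O)CC(=O)C(C)C
F9 | step 10 | 3-[(dimethylamino)methyl]-2,4-dihydroxy-6-[(3-methylbut-2-en-1-yl)oxy]benzophenone | CC(C)=CCOc1cc(O)c(CN(C)C)c(O)c1C(=O)c1ccccc1
A1 | alternative 1 | sarothralin bis(methoxymethyl) ether | COCOc1cc(OCC=C(C)C)c(C(=O)c2ccccc2)c(OCOC)c1CC1=C(O)C(C)(C)C(=O)C(C(=O)C(C)C)=C1O
A2 | alternative 1 | 1-{3-benzoyl-2,6-bis(methoxymethoxy)-4-[(3-methylbut-2-en-1-yl)oxy]phenyl}-6-methylheptane-3,5-dione | COCOc1cc(OCC=C(C)C)c(C(=O)c2ccccc2)c(OCOC)c1CCC(=O)CC(=O)C(C)C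
A3 | alternative 1 | dimethyl 2,2-dimethylmalonate | COC(=O)C(C)(C)C(=O)OC
A4 | alternative 2 | 2,4-bis(allyloxy)-6-[(3-methylbut-2-en-1-yl)oxy]benzophenone | C=CCOc1cc(OCC=C(C)C)c(C(=O)c2ccccc2)c(OCC=C)c1
A5 | alternative 2 | 2,4,6-trifluorobenzophenone | O=C(c1ccccc1)c1c(F)cc(F)cc1F
A6 | alternative 2 | lithium 3-methylbut-2-en-1-olate | [Li+].[O-]CC=C(C)C
A7 | alternative 2 | potassium prop-2-en-1-olate | [K+].[O-]CC=C
A8 | alternative 3 | 3-benzoyl-2,6-bis(methoxymethoxy)-4-[(3-methylbut-2-en-1-yl)oxy]benzaldehyde | COCOc1c(C(=O)c2ccccc2)c(OCC=C(C)C)cc(OCOC)c1C=O
A9 | alternative 3 | 3-iodo-2,6-bis(methoxymethoxy)-4-[(3-methylbut-2-en-1-yl)oxy]benzaldehyde | COCOc1c(I)c(OCC=C(C)C)cc(OCOC)c1C=O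
A10 | alternative 3 | phenylboronic acid | OB(O)c1ccccc1
A11 | alternative 3 | carbon monoxide | [C-]#[O+]
A12 | alternative 3 | 2,6-bis(methoxymethoxy)-4-[(3-methylbut-2-en-1-yl)oxy]benzaldehyde | COCOc1cc(OCC=C(C)C)cc(OCOC)c1C=O
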